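**Retrosynthetic overview**
1. Sauriol B (22) ⇐ tri-O-benzyl ether 21 ⇐ dimesylate 20 ⇐ (2R,3R)-diol 19: both C-methyls (C9, C9') are taken back to CH2OH.
2. 19 ⇐ hexenol 17 ⇐ γ,δ-unsaturated acid 16: the CO2H carbon is C9 and the propenyl CH on C8' is C9'.
3. 16 ⇐ Ireland–Claisen rearrangement of allylic ester 13, which forms C8–C8' and both stereocentres from one carbinol stereocentre. 13 ⇐ acid 6 (from 5-hydroxyvanillin 1) + (R,E)-allylic alcohol 12 (from aldehyde 7 and (R)-but-3-yn-2-ol 10).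
4. Enabling feature: the acyclic C9–C8–C8'–C9' unit, two vicinal CH stereocentres each bearing a methyl and a benzylic CH2 (C7, C7') to one arene. Raising methyl C9 to CO2H and methyl C9' to an alkene CH turns C9–C8–C8'–C9' into C1–C2–C3–C4 of a pent-4-enoic acid, the Claisen retron.
5. Rings: none is formed; the two benzene rings arrive with aldehydes 1 and 7.

Key step: step 8

Remark on the chemistry: lignan numbering is used (C7–C9 for the 3-methoxy-4,5-dihydroxyphenyl half, C7'–C9' for the syringyl half). The target is (8R,8'R), the like (non-meso-type) diastereomer. Ar = 3,4-bis(benzyloxy)-5-methoxyphenyl, Ar' = 4-(benzyloxy)-3,5-dimethoxyphenyl.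

**Route**

Step 1
Reactants: 1 3,4-dihydroxy-5-methoxybenzaldehyde (5-hydroxyvanillin)
Product: 2 3,4-bis(benzyloxy)-5-methoxybenzaldehyde
Conditions: BnBr (2.3 equiv), K2CO3, DMF, 60 °C
Reagents that add atoms: benzyl bromide, BrCc1ccccc1
Why: Williamson ether synthesis; both phenoxides are alkylated by benzyl bromide and the aldehyde is inert to carbonate.

Step 2
Reactants: 2 3,4-bis(benzyloxy)-5-methoxybenzaldehyde; 3 Meldrum's acid (2,2-dimethyl-1,3-dioxane-4,6-dione)
Product: 6 3-[3,4-bis(benzyloxy)-5-methoxyphenyl]propanoic acid, via arylidene Meldrum's acid 4 (not isolated), via arylmethyl Meldrum's acid 5 (not isolated)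
Conditions: HCO2H–Et3N (5:2), rt → 100 °C; aq. HCl work-up
Reagents that add atoms: none
Why: Knoevenagel condensation, conjugate transfer hydrogenation by triethylammonium formate and hydrolysis/decarboxylation of the dioxanedione (reductive Meldrum's acid alkylation) should give the saturated acid without the catalytic hydrogenation that would cleave the benzyl ethers.

Step 3
Reactants: 7 4-(benzyloxy)-3,5-dimethoxybenzaldehyde
Product: 8 [4-(benzyloxy)-3,5-dimethoxyphenyl]methanol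
Conditions: NaBH4, MeOH, 0 °C
Reagents that add atoms: none
Why: Borohydride reduction of an aryl aldehyde; the ethers are inert.

Step 4
Reactants: 8 [4-(benzyloxy)-3,5-dimethoxyphenyl]methanol
Product: 9 2-(benzyloxy)-5-(bromomethyl)-1,3-dimethoxybenzene
Conditions: PBr3, CH2Cl2, 0 °C; used crude
Reagents that add atoms: phosphorus tribromide, BrP(Br)Br
Why: Conversion of a benzylic alcohol into the bromide through its phosphite ester; the labile electron-rich bromide is to be used at once.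

Step 5
Reactants: 9 2-(benzyloxy)-5-(bromomethyl)-1,3-dimethoxybenzene; 10 (R)-but-3-yn-2-ol
Product: 11 (2R)-5-[4-(benzyloxy)-3,5-dimethoxyphenyl]pent-3-yn-2-ol
Conditions: CuI (20 mol%), NaI (20 mol%), Cs2CO3, MeCN, rt → 40 °C
Reagents that add atoms: none
Why: Copper-mediated sp–sp3 coupling of a terminal alkyne with a benzylic halide (alkylation of the copper acetylide at carbon); carbonate does not deprotonate the secondary alcohol and the carbinol centre is not touched.

Step 6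
Reactants: 11 (2R)-5-[4-(benzyloxy)-3,5-dimethoxyphenyl]pent-3-yn-2-ol
Product: 12 (2R,3E)-5-[4-(benzyloxy)-3,5-dimethoxyphenyl]pent-3-en-2-ol
Conditions: Red-Al, THF, 0 °C → rt; aq. Rochelle salt
Reagents that add atoms: none
Why: Alkoxide-directed trans-hydroalumination of a propargylic alcohol followed by protonolysis should give only the E-allylic alcohol, with the carbinol configuration unchanged.

Step 7
Reactants: 6 3-[3,4-bis(benzyloxy)-5-methoxyphenyl]propanoic acid; 12 (2R,3E)-5-[4-(benzyloxy)-3,5-dimethoxyphenyl]pent-3-en-2-ol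
Product: 13 (2R,3E)-5-[4-(benzyloxy)-3,5-dimethoxyphenyl]pent-3-en-2-yl 3-[3,4-bis(benzyloxy)-5-methoxyphenyl]propanoate
Conditions: DIC, DMAP (cat.), CH2Cl2, 0 °C → rt
Reagents that add atoms: none
Why: Steglich esterification acylates the alcohol oxygen, so the carbinol C–O bond is not broken and the R configuration and E geometry are retained.

Step 8
Reactants: 13 (2R,3E)-5-[4-(benzyloxy)-3,5-dimethoxyphenyl]pent-3-en-2-yl 3-[3,4-bis(benzyloxy)-5-methoxyphenyl]propanoate
Product: 16 (2R,3S,4E)-2-[3,4-bis(benzyloxy)-5-methoxybenzyl]-3-[4-(benzyloxy)-3,5-dimethoxybenzyl]hex-4-enoic acid, via silyl ketene acetal 14 (not isolated), via silyl ester 15 (not isolated)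
Conditions: LDA, THF–DMPU (ca. 45 vol% DMPU), −78 °C; TBSCl, −78 °C → rt, then 50 °C; 1 M HCl
Reagents that add atoms: tert-butyldimethylsilyl chloride, CC(C)(C)[Si](C)(C)Cl (its silyl group stands in 14 and 15 only and is lost on work-up)
Why: LDA in THF–DMPU should deprotonate the ester α-CH2 (far more acidic than the allylic/benzylic CH2) through an open transition state to the Z(O)-enolate (ArCH2 cis to OLi), which TBSCl traps on oxygen as 14; on warming, 14 undergoes a concerted suprafacial [3,3]-sigmatropic shift that breaks the carbinol C–O bond and forms C8–C8' (C2–C3 of 16), and silyl ester 15 is hydrolysed on work-up. The closest known reaction type is the Ireland–Claisen rearrangement of E-configured secondary allylic alkanoates with 1,3-chirality transfer. No ring is closed; the six-membered array exists only in the chair transition state. Both new stereocentres arise there: with CH2Ar' on the E-alkene, CH2Ar on the Z(O)-ketene acetal and the carbinol methyl all equatorial, the two benzyl groups end up syn along the CO2H–C2–C3–CH= chain, and the (R)-carbinol fixes the face of bond formation so that both centres take the arrangement that becomes 8R,8'R in the target, with an E-propenyl group. The step needs control of enolate geometry (secured by the dissociating co-solvent DMPU), chair over boat (favoured for acyclic substrates) and an equatorial methyl (the axial alternative is strained); any anti diastereomer from residual E(O)-enolate should be separable at 16 or 19.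

Step 9
Reactants: 16 (2R,3S,4E)-2-[3,4-bis(benzyloxy)-5-methoxybenzyl]-3-[4-(benzyloxy)-3,5-dimethoxybenzyl]hex-4-enoic acid
Product: 17 (2R,3S,4E)-2-[3,4-bis(benzyloxy)-5-methoxybenzyl]-3-[4-(benzyloxy)-3,5-dimethoxybenzyl]hex-4-en-1-ol
Conditions: LiAlH4, THF, 0 °C → rt
Reagents that add atoms: none
Why: Hydride reduction of a carboxylic acid to the primary alcohol; the carboxylate is not enolised, so C2 keeps its configuration, and alkene and aryl benzyl ethers are inert.

Step 10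
Reactants: 17 (2R,3S,4E)-2-[3,4-bis(benzyloxy)-5-methoxybenzyl]-3-[4-(benzyloxy)-3,5-dimethoxybenzyl]hex-4-en-1-ol
Product: 19 (2R,3R)-2-[3,4-bis(benzyloxy)-5-methoxybenzyl]-3-[4-(benzyloxy)-3,5-dimethoxybenzyl]butane-1,4-diol, via ozonide 18 (not isolated)
Conditions: O3, CH2Cl2, −78 °C (Sudan III end point); then NaBH4, MeOH, −78 °C → rt
Reagents that add atoms: ozone, [O-][O+]=O
Why: Ozonolysis with reductive borohydride work-up cleaves the disubstituted alkene, which reacts far faster than the alkoxyarenes when the ozone dose is limited by the indicator, and reduction in the same flask avoids an epimerisable α-branched aldehyde.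

Step 11
Reactants: 19 (2R,3R)-2-[3,4-bis(benzyloxy)-5-methoxybenzyl]-3-[4-(benzyloxy)-3,5-dimethoxybenzyl]butane-1,4-diol
Product: 20 (2R,3R)-2-[3,4-bis(benzyloxy)-5-methoxybenzyl]-3-[4-(benzyloxy)-3,5-dimethoxybenzyl]butane-1,4-diyl dimethanesulfonate
Conditions: MsCl (3 equiv), Et3N, CH2Cl2, 0 °C
Reagents that add atoms: methanesulfonyl chloride, CS(=O)(=O)Cl
Why: O-sulfonylation of both primary alcohols with excess reagent at low temperature, fast enough to outrun cyclisation of the monomesylate; the stereocentres are not involved.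

Step 12
Reactants: 20 (2R,3R)-2-[3,4-bis(benzyloxy)-5-methoxybenzyl]-3-[4-(benzyloxy)-3,5-dimethoxybenzyl]butane-1,4-diyl dimethanesulfonate
Product: 21 1,2-bis(benzyloxy)-5-[(2R,3R)-4-[4-(benzyloxy)-3,5-dimethoxyphenyl]-2,3-dimethylbutyl]-3-methoxybenzene (tri-O-benzyl sauriol B)
Conditions: LiAlH4, THF, 0 °C → reflux
Reagents that add atoms: none
Why: SN2 displacement of both primary mesylates by hydride turns the two CH2OMs groups into the C9 and C9' methyls, the established deoxygenation of dibenzylbutanediol dimesylates; the stereocentres are untouched.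

Step 13
Reactants: 21 tri-O-benzyl sauriol B
Product: 22 sauriol B, 5-[(2R,3R)-4-(4-hydroxy-3,5-dimethoxyphenyl)-2,3-dimethylbutyl]-3-methoxybenzene-1,2-diol
Conditions: H2 (1 atm), 10% Pd/C, EtOAc–MeOH, rt; work-up under argon
Reagents that add atoms: none
Why: Hydrogenolysis of the three aryl benzyl ethers frees the catechol and the syringyl phenol; methyl ethers and the saturated chain are inert, and air is excluded to protect the catechol.

**Compound list**
1 | 3,4-dihydroxy-5-methoxybenzaldehyde | O=Cc1cc(OC)c(O)c(O)c1 | starting material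
2 | 3,4-bis(benzyloxy)-5-methoxybenzaldehyde | O=Cc1cc(OC)c(OCc2ccccc2)c(OCc2ccccc2)c1 | intermediate
3 | Meldrum's acid | CC1(C)OC(=O)CC(=O)O1 | starting material
4 | 5-[3,4-bis(benzyloxy)-5-methoxybenzylidene]-2,2-dimethyl-1,3-dioxane-4,6-dione | CC1(C)OC(=O)C(=Cc2cc(OC)c(OCc3ccccc3)c(OCc3ccccc3)c2)C(=O)O1 | intermediate
5 | 5-[3,4-bis(benzyloxy)-5-methoxybenzyl]-2,2-dimethyl-1,3-dioxane-4,6-dione | CC1(C)OC(=O)C(Cc2cc(OC)c(OCc3ccccc3)c(OCc3ccccc3)c2)C(=O)O1 | intermediate
6 | 3-[3,4-bis(benzyloxy)-5-methoxyphenyl]propanoic acid | OC(=O)CCc1cc(OC)c(OCc2ccccc2)c(OCc2ccccc2)c1 | intermediate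
7 | 4-(benzyloxy)-3,5-dimethoxybenzaldehyde | O=Cc1cc(OC)c(OCc2ccccc2)c(OC)c1 | starting material
8 | [4-(benzyloxy)-3,5-dimethoxyphenyl]methanol | OCc1cc(OC)c(OCc2ccccc2)c(OC)c1 | intermediate
9 | 2-(benzyloxy)-5-(bromomethyl)-1,3-dimethoxybenzene | BrCc1cc(OC)c(OCc2ccccc2)c(OC)c1 | intermediate
10 | (R)-but-3-yn-2-ol | C[C@@H](O)C#C | starting material
11 | (2R)-5-[4-(benzyloxy)-3,5-dimethoxyphenyl]pent-3-yn-2-ol | C[C@@H](O)C#CCc1cc(OC)c(OCc2ccccc2)c(OC)c1 | intermediate
12 | (2R,3E)-5-[4-(benzyloxy)-3,5-dimethoxyphenyl]pent-3-en-2-ol | C[C@@H](O)/C=C/Cc1cc(OC)c(OCc2ccccc2)c(OC)c1 | intermediate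
13 | (2R,3E)-5-[4-(benzyloxy)-3,5-dimethoxyphenyl]pent-3-en-2-yl 3-[3,4-bis(benzyloxy)-5-methoxyphenyl]propanoate | O=C(CCc1cc(OC)c(OCc2ccccc2)c(OCc2ccccc2)c1)O[C@H](C)/C=C/Cc1cc(OC)c(OCc2ccccc2)c(OC)c1 | intermediate
14 | O-TBS ketene acetal of 13, ArCH2 cis to OSi (Z), carbinol R, alkene E | CC(C)(C)[Si](C)(C)O/C(=C\Cc1cc(OC)c(OCc2ccccc2)c(OCc2ccccc2)c1)O[C@H](C)/C=C/Cc1cc(OC)c(OCc2ccccc2)c(OC)c1 | intermediate
15 | tert-butyldimethylsilyl ester of 16 | CC(C)(C)[Si](C)(C)OC(=O)[C@H](Cc1cc(OC)c(OCc2ccccc2)c(OCc2ccccc2)c1)[C@@H](Cc1cc(OC)c(OCc2ccccc2)c(OC)c1)/C=C/C | intermediate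
16 | (2R,3S,4E)-2-[3,4-bis(benzyloxy)-5-methoxybenzyl]-3-[4-(benzyloxy)-3,5-dimethoxybenzyl]hex-4-enoic acid | OC(=O)[C@H](Cc1cc(OC)c(OCc2ccccc2)c(OCc2ccccc2)c1)[C@@H](Cc1cc(OC)c(OCc2ccccc2)c(OC)c1)/C=C/C | intermediate
17 | (2R,3S,4E)-2-[3,4-bis(benzyloxy)-5-methoxybenzyl]-3-[4-(benzyloxy)-3,5-dimethoxybenzyl]hex-4-en-1-ol | OC[C@H](Cc1cc(OC)c(OCc2ccccc2)c(OCc2ccccc2)c1)[C@@H](Cc1cc(OC)c(OCc2ccccc2)c(OC)c1)/C=C/C | intermediate
18 | secondary ozonide of 17 (5-methyl-1,2,4-trioxolan-3-yl in place of propenyl, mixture at the trioxolane carbons) | OC[C@H](Cc1cc(OC)c(OCc2ccccc2)c(OCc2ccccc2)c1)[C@@H](Cc1cc(OC)c(OCc2ccccc2)c(OC)c1)C1OOC(C)O1 | intermediate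
19 | (2R,3R)-2-[3,4-bis(benzyloxy)-5-methoxybenzyl]-3-[4-(benzyloxy)-3,5-dimethoxybenzyl]butane-1,4-diol | OC[C@H](Cc1cc(OC)c(OCc2ccccc2)c(OCc2ccccc2)c1)[C@@H](Cc1cc(OC)c(OCc2ccccc2)c(OC)c1)CO | intermediate
20 | (2R,3R)-2-[3,4-bis(benzyloxy)-5-methoxybenzyl]-3-[4-(benzyloxy)-3,5-dimethoxybenzyl]butane-1,4-diyl dimethanesulfonate | CS(=O)(=O)OC[C@H](Cc1cc(OC)c(OCc2ccccc2)c(OCc2ccccc2)c1)[C@@H](Cc1cc(OC)c(OCc2ccccc2)c(OC)c1)COS(C)(=O)=O | intermediate
21 | 1,2-bis(benzyloxy)-5-[(2R,3R)-4-[4-(benzyloxy)-3,5-dimethoxyphenyl]-2,3-dimethylbutyl]-3-methoxybenzene | C[C@H](Cc1cc(OC)c(OCc2ccccc2)c(OCc2ccccc2)c1)[C@@H](Cc1cc(OC)c(OCc2ccccc2)c(OC)c1)C | intermediate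
22 | sauriol B, 5-[(2R,3R)-4-(4-hydroxy-3,5-dimethoxyphenyl)-2,3-dimethylbutyl]-3-methoxybenzene-1,2-diol | C[C@H](Cc1cc(OC)c(O)c(O)c1)[C@@H](Cc1cc(OC)c(O)c(OC)c1)C | target

**Count**
Total steps: 13. Longest linear sequence: 11 steps (steps 3–13, from 7).

**Steps most likely to fail, with fallbacks**

Step 8. Incomplete control of enolate geometry in THF–DMPU, or partial reaction through a boat, would erode the syn selectivity at C8/C8'. The fallback inverts both control elements so that the kinetically most dependable enolate, the E(O)-enolate from LDA in THF alone, is used. It sets out from 9 and 6. Bromide 9 would be coupled (CuI, Cs2CO3, MeCN) with commercial (S)-but-3-yn-2-ol (C[C@H](O)C#C) to (2S)-5-[4-(benzyloxy)-3,5-dimethoxyphenyl]pent-3-yn-2-ol F1. Lindlar semihydrogenation (H2, Pd/CaCO3–Pb, quinoline, EtOAc) should give (2S,3Z)-5-[4-(benzyloxy)-3,5-dimethoxyphenyl]pent-3-en-2-ol F2. DIC/DMAP esterification with 6 would give the (2S,3Z)-pentenyl 3-arylpropanoate F3. LDA/THF then TBSCl (−78 °C → rt) should give the silyl ketene acetal with ArCH2 trans to OSi F4. Its chair transition state carries CH2Ar and CH2Ar' axial and the methyl equatorial (an axial methyl would clash with the axial Z-substituent), and leads to the same silyl ester 15. The fallback comes back to the route at 16.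

Step 12. Hydride attack at sulfur of one mesylate would free an alkoxide that closes onto the neighbouring CH2OMs to give a tetrahydrofuran; elimination could also compete. The fallback removes the two oxygens one at a time, so that a 1,4-bis-electrophile never exists. It sets out from 17. MsCl/Et3N would give (2R,3S,4E)-2-[3,4-bis(benzyloxy)-5-methoxybenzyl]-3-[4-(benzyloxy)-3,5-dimethoxybenzyl]hex-4-en-1-yl methanesulfonate F5. LiEt3BH in THF should give 1,2-bis(benzyloxy)-5-[(2R,3R,4E)-3-[4-(benzyloxy)-3,5-dimethoxybenzyl]-2-methylhex-4-en-1-yl]-3-methoxybenzene F6. Ozonolysis (O3, CH2Cl2, −78 °C) would pass through the ozonide of this alkene F7, and NaBH4 would give (2R,3R)-2-[4-(benzyloxy)-3,5-dimethoxybenzyl]-4-[3,4-bis(benzyloxy)-5-methoxyphenyl]-3-methylbutan-1-ol F8. MsCl/Et3N would give its methanesulfonate F9, and LiAlH4 reduction comes back to the route at 21.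

Step 5. Base-induced propargyl-to-allenyl isomerisation of the skipped aryl-alkyne, O-benzylation of the carbinol or solvolysis of the electron-rich benzylic bromide could lower the yield. The fallback makes the same bond by a base-free sp3–sp2 coupling that also sets the E-alkene. It sets out from 10 and 9. Palladium-catalysed hydrostannation of 10 (Bu3SnH, PdCl2(PPh3)2 cat., THF) should give (2R,3E)-4-(tributylstannyl)but-3-en-2-ol F10, to be freed from its regioisomer by chromatography. Stille coupling with 9 (Pd2(dba)3, tri(2-furyl)phosphine, THF, 60 °C) comes back to the route at 12, so that 11 and step 6 are bypassed.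

**Further compounds**
F1 | step 8 | (2S)-5-[4-(benzyloxy)-3,5-dimethoxyphenyl]pent-3-yn-2-ol | C[C@H](O)C#CCc1cc(OC)c(OCc2ccccc2)c(OC)c1
F2 | step 8 | (2S,3Z)-5-[4-(benzyloxy)-3,5-dimethoxyphenyl]pent-3-en-2-ol | C[C@H](O)/C=C\Cc1cc(OC)c(OCc2ccccc2)c(OC)c1
F3 | step 8 | (2S,3Z)-5-[4-(benzyloxy)-3,5-dimethoxyphenyl]pent-3-en-2-yl 3-[3,4-bis(benzyloxy)-5-methoxyphenyl]propanoate | O=C(CCc1cc(OC)c(OCc2ccccc2)c(OCc2ccccc2)c1)O[C@@H](C)/C=C\Cc1cc(OC)c(OCc2ccccc2)c(OC)c1
F4 | step 8 | O-TBS ketene acetal of F3, ArCH2 trans to OSi (E) | CC(C)(C)[Si](C)(C)O/C(=C/Cc1cc(OC)c(OCc2ccccc2)c(OCc2ccccc2)c1)O[C@@H](C)/C=C\Cc1cc(OC)c(OCc2ccccc2)c(OC)c1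
F5 | step 12 | (2R,3S,4E)-2-[3,4-bis(benzyloxy)-5-methoxybenzyl]-3-[4-(benzyloxy)-3,5-dimethoxybenzyl]hex-4-en-1-yl methanesulfonate | CS(=O)(=O)OC[C@H](Cc1cc(OC)c(OCc2ccccc2)c(OCc2ccccc2)c1)[C@@H](Cc1cc(OC)c(OCc2ccccc2)c(OC)c1)/C=C/C
F6 | step 12 | 1,2-bis(benzyloxy)-5-[(2R,3R,4E)-3-[4-(benzyloxy)-3,5-dimethoxybenzyl]-2-methylhex-4-en-1-yl]-3-methoxybenzene | C[C@H](Cc1cc(OC)c(OCc2ccccc2)c(OCc2ccccc2)c1)[C@@H](Cc1cc(OC)c(OCc2ccccc2)c(OC)c1)/C=C/C
F7 | step 12 | secondary ozonide of F6 (mixture at the trioxolane carbons) | C[C@H](Cc1cc(OC)c(OCc2ccccc2)c(OCc2ccccc2)c1)[C@@H](Cc1cc(OC)c(OCc2ccccc2)c(OC)c1)C1OOC(C)O1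
F8 | step 12 | (2R,3R)-2-[4-(benzyloxy)-3,5-dimethoxybenzyl]-4-[3,4-bis(benzyloxy)-5-methoxyphenyl]-3-methylbutan-1-ol | C[C@H](Cc1cc(OC)c(OCc2ccccc2)c(OCc2ccccc2)c1)[C@@H](Cc1cc(OC)c(OCc2ccccc2)c(OC)c1)CO
F9 | step 12 | (2R,3R)-2-[4-(benzyloxy)-3,5-dimethoxybenzyl]-4-[3,4-bis(benzyloxy)-5-methoxyphenyl]-3-methylbutyl methanesulfonate | C[C@H](Cc1cc(OC)c(OCc2ccccc2)c(OCc2ccccc2)c1)[C@@H](Cc1cc(OC)c(OCc2ccccc2)c(OC)c1)COS(C)(=O)=O
F10 | step 5 | (2R,3E)-4-(tributylstannyl)but-3-en-2-ol | C[C@@H](O)/C=C/[Sn](CCCC)(CCCC)CCCC
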